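Assumption: Reformatsky reagent 3, ethoxyacetylene 16 and auxiliary 6 are bought (3 and 16 as their commercial solutions). The descriptor (3R) follows from the ranking C2 > C1' > C4 > H at C3 of the target SMILES.

## The problem

The target is an isoflavan. Its ring C (O1, C2, C3, C4, C4a, C8a) is fused along C4a–C8a to a fully substituted phloroglucinol-type ring A and carries ring B, a 4-hydroxy-2-methoxyphenyl group, at C3. C3 (R) is the only stereocentre, so nothing in the molecule can relay or correct it. It has to be set by an external controller and then kept out of any step that would make it enolisable. Ring A is the real difficulty: its three oxygens are all different (ring ether O1 on C8a, methoxyl on C5, free hydroxyl on C7) and the prenyl group sits on C6 between two of them. A route from a symmetrical phloroglucinol must therefore tell three oxygens apart and then choose C6 over the equally activated C8. The prenyl alkene next to a free phenol closes to a dimethylchroman under acid and is reduced under hydrogenation, so the last protecting group must fall to fluoride. The enabling feature is that the six carbons of ring A divide into a four-carbon vinylketene (C7, C4a, C8a, C8) and a two-carbon ynol ether (C5, C6). The ketene oxygen becomes the C7 hydroxyl, the alkyne oxygen the C5 methoxyl, and the C8a oxygen is the ring C ether oxygen already in place, so ring A can be made last from a four-membered ring fused to a finished, enantiopure ring C.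

## Retrosynthesis

**31 to 30.** Only the O–Si bond of ring B is cut. A triisopropylsilyl ether is chosen over an acetal, a benzyl or an allyl ether because it survives zinc and titanium enolates, hydride, dilute acid and heat, and leaves with fluoride. The forward step must only spare the prenyl group and the phenols.

**30 to 21 and 25.** The bonds C4a–C5, C6–C7 and C7–C8 are cut, which removes ring A altogether. The neighbouring cuts (O1–C2 or C4–C4a with ring A intact) all need a pentasubstituted arene with three different oxygens and a correctly placed prenyl group as a building block. This cut replaces that arene by the bicyclic enone 21 and the C8 ynol ether 25. The forward reaction must open the cyclobutenone, join ketene and alkyne in one orientation only, and close ring A by electrocyclisation without touching C3.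

**25 to 22 and 23.** The bond between the acetylide carbon and the allylic CH2 is cut. Chloroacetal 22 is the practical source of methoxyacetylide, and the methyl ether is preferred to the ethyl ether because it has no retro-ene pathway at the temperature of the key step. The forward step must alkylate at the primary end of prenyl bromide 23.

**21 to 20.** The O–CH2 bond of the dihydropyran ring (O1–C2 of the chroman) is cut to give hydroxy enol 20. Cutting instead at the O–C(sp2) bond leads to the same compound, but the Mitsunobu direction uses the acidity of the vinylogous acid and cannot give a double-bond isomer. The forward step must favour intramolecular O-alkylation; C-alkylation would give a four-membered ring.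

**20 to 19, then 15 and 16.** Hydrolysis of vinylogous ester 19 gives 20, and the two ring bonds of 19 made by ketene–ynol ether cycloaddition are cut to acid 15 and ethoxyacetylene 16. The other pairing (parent ketene with a chain-bearing ynol ether) was set aside for three reasons:
- it needs gaseous ketene;
- it needs an acetylide alkylation of a β-aryl primary halide that invites elimination;
- its precursor is a mono-protected 2-aryl-1,3-propanediol, chiral only through its protecting group.

Placing the chain on the sp3 carbon of 19 does no harm, because in the derived cyclobutane-1,3-dione that carbon lies between both carbonyls and becomes the enol carbon of 20.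

**15 to 12, 11, then 8 and 9.** The C3–C4 bond is cut: acid 15 comes from hydroxy ester 12 by silylation and ester cleavage, 12 from imide 11 by reduction, and 11 from a Michael addition of imide 8 to acrylate 9. This puts the one-carbon oxygen arm and the three-carbon acid arm on C3 in a single C–C bond formation with different oxidation states from the start. The forward step needs facial control by the auxiliary, and the reduction must spare the tert-butyl ester.

**8 to 5 and 6; 5 to 4; 4 to 2 and 3; 2 to 1.** The N-acyl bond, the tert-butyl ester, the aryl–CH2 bond and the O–Si bond are cut in turn, back to bromophenol 1, zinc enolate 3 and auxiliary 6. A palladium-catalysed coupling of 3 is preferred to a strongly basic enolate arylation because it is neutral to the aryl silyl ether.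

## Roads not taken

Alternative 1: The cut is at C3–C1' and C4–C4a around a two-carbon vinyl unit. An ate complex from a vinylboronic ester and lithiated ring B would couple with aryl triflate A2 under palladium catalysis with a chiral bisphosphine. A 1,2-shift forms C3–C1' and reductive elimination forms C4–C4a, giving boronate A1. This road is more convergent than the chosen one, sets C3 by a catalyst, and would probably have a shorter longest linear sequence. Its weak points lie in A2. A2 is a fully substituted, doubly ortho-flanked, electron-rich triflate, so it is a poor partner for oxidative addition. Making it contains the whole ring A problem: three different oxygens and prenyl on the right carbon, starting from a symmetrical phenol. After the coupling, boron still has to be homologated by one carbon and oxidised to give C2, and three acetals must be removed with acid beside a prenylated phenol before ring C can close. Against its convergence and catalytic asymmetry, the chosen plan sets a ring A whose substitution follows from connectivity and a final deprotection with fluoride. It pays with a stoichiometric auxiliary and more linear steps.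

Alternative 2: The cut is at O1–C2. Photo-oxidation of the 1,1-disubstituted styrene in phenol A4 by an acridinium catalyst would let the C8a hydroxyl add 6-endo to the terminal carbon. A chiral thiol would then give hydrogen to the C3 radical to form chroman A3. The merits are a redox-neutral, atom-economic closure of ring C under mild conditions with both catalysts in small amounts. If the hydrogen transfer were selective, this would be the most economical way to make ring C and C3 together. The weak points are three:
- enantioselective hydrogen transfer from a thiol to a benzylic radical is not an established source of high selectivity;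
- the prenyl alkene and the electron-rich rings compete with the styrene for the oxidant;
- A4 again needs ring A fully differentiated and prenylated beforehand, and the acetals must come off with acid.

The chosen plan has one speculative step too, but that step creates no stereocentre; C3 comes from a reliable auxiliary-controlled reaction.

Alternative 3: The cut is at C3–C4 and at the O1–C2 acyl bond. Base would release an ortho-quinone methide from sulfone A6. A chiral ammonium enolate, formed from an activated ring B arylacetic ester and an isothiourea, would trap it to give dihydrocoumarin A5. In one respect this is better than the chosen plan: C3 and ring C are made together by an organocatalyst from two simple partners. The weak points are four: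
- the quinone methide has no substituent at C4 and oligomerises easily;
- C3 in A5 lies between a lactone carbonyl and an aryl ring and can epimerise under the base and during the reduction that must turn C2 into CH2, which costs two or three extra steps through a diol;
- A6 carries the same ring A burden as A2 and A4;
- the end game again needs acid.

The chosen plan sets against this a C3 that is never adjacent to a carbonyl after step 6, and a ring A built without any choice between C6 and C8.

Key step: step 12

## Route

Step 1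
Reactants: 1 4-bromo-3-methoxyphenol
Product: 2 (4-bromo-3-methoxyphenoxy)triisopropylsilane
Conditions: i-Pr3SiCl, imidazole, DMF, 0 °C to rt
Reagents that add atoms: chlorotriisopropylsilane, CC(C)[Si](Cl)(C(C)C)C(C)C
Why: Standard silylation of a phenol; the bulky aryl silyl ether should survive zinc and titanium enolates, hydride, dilute acid and heat and is removed by fluoride at the end.

Step 2
Reactants: 2 (4-bromo-3-methoxyphenoxy)triisopropylsilane; 3 (2-tert-butoxy-2-oxoethyl)zinc bromide
Product: 4 tert-butyl 2-[2-methoxy-4-(triisopropylsilyloxy)phenyl]acetate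
Conditions: Pd(dba)2 (2 mol %), 1,2,3,4,5-pentaphenyl-1'-(di-tert-butylphosphino)ferrocene (2 mol %), THF, rt to 50 °C
Reagents that add atoms: none
Why: Palladium-catalysed α-arylation with a Reformatsky reagent (Negishi-type coupling of a zinc ester enolate); the neutral conditions tolerate the silyl ether and the electron-rich, ortho-substituted bromide, and the zinc enolate stops at monoarylation.

Step 3
Reactants: 4 tert-butyl 2-[2-methoxy-4-(triisopropylsilyloxy)phenyl]acetate
Product: 5 2-[2-methoxy-4-(triisopropylsilyloxy)phenyl]acetic acid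
Conditions: CF3CO2H, CH2Cl2, 0 °C to rt
Reagents that add atoms: none
Why: Acidolysis of a tert-butyl ester with loss of isobutene; aryl triisopropylsilyl ethers are stable to this acid, and the only activated ring position is shielded by the silyl group.

Step 4
Reactants: 5 2-[2-methoxy-4-(triisopropylsilyloxy)phenyl]acetic acid; 6 (4R)-4-benzyl-1,3-oxazolidin-2-one
Product: 8 (4R)-4-benzyl-3-{2-[2-methoxy-4-(triisopropylsilyloxy)phenyl]acetyl}-1,3-oxazolidin-2-one, via mixed pivalic anhydride 7 (not isolated)
Conditions: t-BuCOCl, Et3N, THF, −20 °C; then 6, LiCl, −20 °C to rt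
Reagents that add atoms: none
Why: N-Acylation of the oxazolidinone through a mixed anhydride; the auxiliary attacks the unhindered arylacetyl carbonyl and not the pivaloyl carbonyl.

Step 5
Reactants: 8 (4R)-4-benzyl-3-{2-[2-methoxy-4-(triisopropylsilyloxy)phenyl]acetyl}-1,3-oxazolidin-2-one; 9 tert-butyl prop-2-enoate
Product: 11 tert-butyl (4R)-5-[(4R)-4-benzyl-2-oxo-1,3-oxazolidin-3-yl]-4-[2-methoxy-4-(triisopropylsilyloxy)phenyl]-5-oxopentanoate, via titanium enolate 10 (not isolated)
Conditions: TiCl3(OiPr) (from TiCl4 and Ti(OiPr)4), i-Pr2NEt, CH2Cl2, 0 °C; then 9, 0 °C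
Reagents that add atoms: none
Why: Auxiliary-controlled titanium enolate Michael addition (Evans-type); soft enolisation gives the chelated Z-enolate 10, and the acrylate adds to the face away from the benzyl group, which sets the future C3. The (4R)-auxiliary is chosen because aryl outranks the new CH2 at this centre, so the usual facial sense gives the (R) descriptor.

Step 6
Reactants: 11 tert-butyl (4R)-5-[(4R)-4-benzyl-2-oxo-1,3-oxazolidin-3-yl]-4-[2-methoxy-4-(triisopropylsilyloxy)phenyl]-5-oxopentanoate
Product: 12 tert-butyl (4R)-5-hydroxy-4-[2-methoxy-4-(triisopropylsilyloxy)phenyl]pentanoate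
Conditions: LiBH4, MeOH (1 equiv), THF, 0 °C
Reagents that add atoms: none
Why: Reductive cleavage of an N-acyloxazolidinone; the activated imide carbonyl is reduced much faster than the tert-butyl ester, the α-aryl centre is not enolised, and auxiliary 6 is recovered.

Step 7
Reactants: 12 tert-butyl (4R)-5-hydroxy-4-[2-methoxy-4-(triisopropylsilyloxy)phenyl]pentanoate
Product: 15 (4R)-5-(tert-butyldimethylsilyloxy)-4-[2-methoxy-4-(triisopropylsilyloxy)phenyl]pentanoic acid, via silyl ether ester 13 (not isolated), via trimethylsilyl ester 14 (not isolated)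
Conditions: t-BuMe2SiOTf, 2,6-lutidine, CH2Cl2, −78 °C; then Me3SiOTf, 0 °C to rt; aq. NaH2PO4
Reagents that add atoms: tert-butyldimethylsilyl trifluoromethanesulfonate, CC(C)(C)[Si](C)(C)OS(=O)(=O)C(F)(F)F
Why: O-Silylation, then silyl triflate-mediated cleavage of the tert-butyl ester (carbonyl silylation, loss of isobutene) to silyl ester 14, which hydrolyses on work-up. The buffered conditions leave the alkyl and aryl silyl ethers intact.

Step 8
Reactants: 15 (4R)-5-(tert-butyldimethylsilyloxy)-4-[2-methoxy-4-(triisopropylsilyloxy)phenyl]pentanoic acid; 16 ethoxyethyne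
Product: 19 4-{(2R)-3-(tert-butyldimethylsilyloxy)-2-[2-methoxy-4-(triisopropylsilyloxy)phenyl]propyl}-3-ethoxycyclobut-2-en-1-one (both epimers at the sp3 ring carbon), via acid chloride 17 (not isolated), via ketene 18 (not isolated)
Conditions: 1-chloro-N,N,2-trimethylprop-1-en-1-amine, CH2Cl2, 0 °C; then 16 (3 equiv), Et3N (slow addition), 0 °C to rt
Reagents that add atoms: none
Why: Neutral acid chloride formation, dehydrochlorination to aldoketene 18 and ketene–ynol ether [2+2] cycloaddition; the nucleophilic terminal carbon of 16 attacks the ketene carbonyl carbon, which gives the 3-ethoxy-4-alkyl regioisomer. The new ring centre forms without control and is erased in step 9.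

Step 9
Reactants: 19 4-{(2R)-3-(tert-butyldimethylsilyloxy)-2-[2-methoxy-4-(triisopropylsilyloxy)phenyl]propyl}-3-ethoxycyclobut-2-en-1-one
Product: 20 3-hydroxy-2-{(2R)-3-hydroxy-2-[2-methoxy-4-(triisopropylsilyloxy)phenyl]propyl}cyclobut-2-en-1-one
Conditions: 1 M aq. HCl, THF, rt
Reagents that add atoms: water, O
Why: Acid hydrolysis of a vinylogous ester to the cyclobutane-1,3-dione, which rests as its more substituted enol, with cleavage of the primary silyl ether in the same operation. In the dione the chain-bearing carbon lies between both carbonyls, so it becomes the enol carbon; the aryl silyl ether withstands dilute acid.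

Step 10
Reactants: 20 3-hydroxy-2-{(2R)-3-hydroxy-2-[2-methoxy-4-(triisopropylsilyloxy)phenyl]propyl}cyclobut-2-en-1-one
Product: 21 (4R)-4-[2-methoxy-4-(triisopropylsilyloxy)phenyl]-2-oxabicyclo[4.2.0]oct-1(6)-en-7-one
Conditions: PPh3, DIAD, THF (0.01 M), 0 °C to rt
Reagents that add atoms: none
Why: Intramolecular Mitsunobu etherification with a vinylogous acid as the acidic partner; O-alkylation closes a six-membered ring whereas C-alkylation would give a four-membered one. Substitution occurs at the CH2, so the stereocentre is untouched.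

Step 11
Reactants: 22 2-chloro-1,1-dimethoxyethane; 23 1-bromo-3-methylbut-2-ene
Product: 25 1-methoxy-5-methylhex-4-en-1-yne, via lithium methoxyacetylide 24 (not isolated)
Conditions: LiNEt2 (3 equiv, from Et2NH and n-BuLi), THF, −78 to 0 °C; then DMPU, 23, −78 °C to rt
Reagents that add atoms: none
Why: Twofold elimination of the chloroacetal by lithium amide gives acetylide 24, which is alkylated at the primary carbon of the allylic bromide (SN2) in the presence of DMPU. The methyl ynol ether is used because it cannot lose an alkene by a retro-ene reaction on heating.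

Step 12
Reactants: 21 (4R)-4-[2-methoxy-4-(triisopropylsilyloxy)phenyl]-2-oxabicyclo[4.2.0]oct-1(6)-en-7-one; 25 1-methoxy-5-methylhex-4-en-1-yne
Product: 30 (3R)-5-methoxy-3-[2-methoxy-4-(triisopropylsilyloxy)phenyl]-6-(3-methylbut-2-enyl)chroman-7-ol, via vinylketene 26 (not isolated), via spiro cyclobutenone 27 (not isolated), via dienylketene 28 (not isolated), via cyclohexadienone 29 (not isolated)
Conditions: 25 (2 equiv), degassed toluene, sealed tube, 110 °C then 140 °C
Reagents that add atoms: none
Why: Proposed new method: thermal 4π-electrocyclic opening of the strained ring-fused cyclobutenone 21 should give vinylketene 26, whose electrophilic central carbon (future C7) is attacked by the nucleophilic, prenyl-bearing carbon of ynol ether 25; collapse of the zwitterion (a formal [2+2] cycloaddition) forms C6–C7 and C4a–C5 and gives the spiro 4-vinylcyclobutenone 27. A second 4π opening gives dienylketene 28, which closes ring A by a thermal disrotatory 6π-electrocyclisation (forming C7–C8) to dienone 29, and tautomerisation gives phenol 30. The closest known reaction type is the Danheiser benzannulation of 3-alkyl- and 3-arylcyclobutenones with 1-alkoxyalkynes to give resorcinol monoethers; what is new is a 3-alkoxy substituent that is part of a fused dihydropyran ring. No stereocentre is formed, and C3 is not a reacting carbon and has no acidic hydrogen under these neutral conditions. The selectivity needed is the orientation of the ketene–alkyne union, and it is secured by the polarisation of 25, whose oxygen-free carbon is the nucleophile; the ketene oxygen thus becomes the free C7 hydroxyl, the alkyne oxygen the C5 methyl ether, and prenyl can only end on C6. Whichever geometry of 28 forms first, reversible opening of 27 should feed the isomer that can cyclise. The vinylogous-ester stabilisation of 21 is expected to raise the opening temperature, and an excess of 25 is used so that 30 is not acylated by remaining ketene.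

Step 13
Reactants: 30 (3R)-5-methoxy-3-[2-methoxy-4-(triisopropylsilyloxy)phenyl]-6-(3-methylbut-2-enyl)chroman-7-ol
Product: 31 (3R)-3-(4-hydroxy-2-methoxyphenyl)-5-methoxy-6-(3-methylbut-2-enyl)chroman-7-ol
Conditions: Bu4NF, AcOH, THF, 0 °C
Reagents that add atoms: none
Why: Fluoride cleavage of the aryl silyl ether; acetic acid keeps the electron-rich phenols protonated, and the prenyl group, the methyl ethers and C3 are not affected.

## Compound list

1 | 4-bromo-3-methoxyphenol | COc1cc(O)ccc1Br | starting material
2 | (4-bromo-3-methoxyphenoxy)triisopropylsilane | COc1cc(O[Si](C(C)C)(C(C)C)C(C)C)ccc1Br | intermediate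
3 | (2-tert-butoxy-2-oxoethyl)zinc bromide | CC(C)(C)OC(=O)C[Zn]Br | starting material
4 | tert-butyl 2-[2-methoxy-4-(triisopropylsilyloxy)phenyl]acetate | COc1cc(O[Si](C(C)C)(C(C)C)C(C)C)ccc1CC(=O)OC(C)(C)C | intermediate
5 | 2-[2-methoxy-4-(triisopropylsilyloxy)phenyl]acetic acid | COc1cc(O[Si](C(C)C)(C(C)C)C(C)C)ccc1CC(=O)O | intermediate
6 | (4R)-4-benzyl-1,3-oxazolidin-2-one | O=C1N[C@H](Cc2ccccc2)CO1 | starting material
7 | 2-[2-methoxy-4-(triisopropylsilyloxy)phenyl]acetic 2,2-dimethylpropanoic anhydride | COc1cc(O[Si](C(C)C)(C(C)C)C(C)C)ccc1CC(=O)OC(=O)C(C)(C)C | intermediate (not isolated)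
8 | (4R)-4-benzyl-3-{2-[2-methoxy-4-(triisopropylsilyloxy)phenyl]acetyl}-1,3-oxazolidin-2-one | COc1cc(O[Si](C(C)C)(C(C)C)C(C)C)ccc1CC(=O)N1[C@H](Cc2ccccc2)COC1=O | intermediate
9 | tert-butyl prop-2-enoate | C=CC(=O)OC(C)(C)C | starting material
10 | (Z)-dichloro(propan-2-olato)titanium enolate of 8 | COc1cc(O[Si](C(C)C)(C(C)C)C(C)C)ccc1/C=C(\O[Ti](Cl)(Cl)OC(C)C)N1[C@H](Cc2ccccc2)COC1=O | intermediate (not isolated)
11 | tert-butyl (4R)-5-[(4R)-4-benzyl-2-oxo-1,3-oxazolidin-3-yl]-4-[2-methoxy-4-(triisopropylsilyloxy)phenyl]-5-oxopentanoate | COc1cc(O[Si](C(C)C)(C(C)C)C(C)C)ccc1[C@@H](CCC(=O)OC(C)(C)C)C(=O)N1[C@H](Cc2ccccc2)COC1=O | intermediate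
12 | tert-butyl (4R)-5-hydroxy-4-[2-methoxy-4-(triisopropylsilyloxy)phenyl]pentanoate | COc1cc(O[Si](C(C)C)(C(C)C)C(C)C)ccc1[C@@H](CCC(=O)OC(C)(C)C)CO | intermediate
13 | tert-butyl (4R)-5-(tert-butyldimethylsilyloxy)-4-[2-methoxy-4-(triisopropylsilyloxy)phenyl]pentanoate | COc1cc(O[Si](C(C)C)(C(C)C)C(C)C)ccc1[C@@H](CCC(=O)OC(C)(C)C)CO[Si](C)(C)C(C)(C)C | intermediate (not isolated)
14 | trimethylsilyl (4R)-5-(tert-butyldimethylsilyloxy)-4-[2-methoxy-4-(triisopropylsilyloxy)phenyl]pentanoate | COc1cc(O[Si](C(C)C)(C(C)C)C(C)C)ccc1[C@@H](CCC(=O)O[Si](C)(C)C)CO[Si](C)(C)C(C)(C)C | intermediate (not isolated)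
15 | (4R)-5-(tert-butyldimethylsilyloxy)-4-[2-methoxy-4-(triisopropylsilyloxy)phenyl]pentanoic acid | COc1cc(O[Si](C(C)C)(C(C)C)C(C)C)ccc1[C@@H](CCC(=O)O)CO[Si](C)(C)C(C)(C)C | intermediate
16 | ethoxyethyne (ethoxyacetylene) | CCOC#C | starting material
17 | (4R)-5-(tert-butyldimethylsilyloxy)-4-[2-methoxy-4-(triisopropylsilyloxy)phenyl]pentanoyl chloride | COc1cc(O[Si](C(C)C)(C(C)C)C(C)C)ccc1[C@@H](CCC(=O)Cl)CO[Si](C)(C)C(C)(C)C | intermediate (not isolated)
18 | (4R)-5-(tert-butyldimethylsilyloxy)-4-[2-methoxy-4-(triisopropylsilyloxy)phenyl]pent-1-en-1-one (ketene) | COc1cc(O[Si](C(C)C)(C(C)C)C(C)C)ccc1[C@@H](CC=C=O)CO[Si](C)(C)C(C)(C)C | intermediate (not isolated)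
19 | 4-{(2R)-3-(tert-butyldimethylsilyloxy)-2-[2-methoxy-4-(triisopropylsilyloxy)phenyl]propyl}-3-ethoxycyclobut-2-en-1-one (both epimers at ring carbon 4) | CCOC1=CC(=O)C1C[C@@H](CO[Si](C)(C)C(C)(C)C)c1ccc(O[Si](C(C)C)(C(C)C)C(C)C)cc1OC | intermediate
20 | 3-hydroxy-2-{(2R)-3-hydroxy-2-[2-methoxy-4-(triisopropylsilyloxy)phenyl]propyl}cyclobut-2-en-1-one | OC1=C(C[C@@H](CO)c2ccc(O[Si](C(C)C)(C(C)C)C(C)C)cc2OC)C(=O)C1 | intermediate
21 | (4R)-4-[2-methoxy-4-(triisopropylsilyloxy)phenyl]-2-oxabicyclo[4.2.0]oct-1(6)-en-7-one | COc1cc(O[Si](C(C)C)(C(C)C)C(C)C)ccc1[C@@H]1COC2=C(C1)C(=O)C2 | intermediate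
22 | 2-chloro-1,1-dimethoxyethane | COC(CCl)OC | starting material
23 | 1-bromo-3-methylbut-2-ene | CC(C)=CCBr | starting material
24 | lithium methoxyacetylide | [Li]C#COC | intermediate (not isolated)
25 | 1-methoxy-5-methylhex-4-en-1-yne | COC#CCC=C(C)C | intermediate
26 | (5R)-5-[2-methoxy-4-(triisopropylsilyloxy)phenyl]-2-methylidene-3-(oxomethylidene)oxane (vinylketene) | COc1cc(O[Si](C(C)C)(C(C)C)C(C)C)ccc1[C@@H]1COC(=C)C(=C=O)C1 | intermediate (not isolated)
27 | (8R)-3-methoxy-8-[2-methoxy-4-(triisopropylsilyloxy)phenyl]-2-(3-methylbut-2-enyl)-5-methylidene-6-oxaspiro[3.5]non-2-en-1-one (both epimers at the spiro carbon) | COc1cc(O[Si](C(C)C)(C(C)C)C(C)C)ccc1[C@@H]1COC(=C)C2(C1)C(=O)C(CC=C(C)C)=C2OC | intermediate (not isolated)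
28 | 2-{methoxy[(5R)-5-[2-methoxy-4-(triisopropylsilyloxy)phenyl]-2-methylideneoxan-3-ylidene]methyl}-5-methylhexa-1,4-dien-1-one (dienylketene) | COc1cc(O[Si](C(C)C)(C(C)C)C(C)C)ccc1[C@@H]1COC(=C)C(C1)=C(OC)C(CC=C(C)C)=C=O | intermediate (not isolated)
29 | (3R)-5-methoxy-3-[2-methoxy-4-(triisopropylsilyloxy)phenyl]-6-(3-methylbut-2-enyl)-3,4-dihydro-2H-chromen-7(8H)-one | COc1cc(O[Si](C(C)C)(C(C)C)C(C)C)ccc1[C@@H]1COC2=C(C1)C(OC)=C(CC=C(C)C)C(=O)C2 | intermediate (not isolated)
30 | (3R)-5-methoxy-3-[2-methoxy-4-(triisopropylsilyloxy)phenyl]-6-(3-methylbut-2-enyl)chroman-7-ol | COc1cc(O[Si](C(C)C)(C(C)C)C(C)C)ccc1[C@@H]1COc2cc(O)c(CC=C(C)C)c(OC)c2C1 | intermediate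
31 | (3R)-3-(4-hydroxy-2-methoxyphenyl)-5-methoxy-6-(3-methylbut-2-enyl)chroman-7-ol | COc1cc(O)ccc1[C@@H]1COc2cc(O)c(CC=C(C)C)c(OC)c2C1 | target

## Step count and uncertain steps

Total: 13 steps. Longest linear sequence: 12 steps (steps 1 to 10, 12 and 13); step 11 is a one-step side branch.

**Step 12 (key step, proposed new method).** The vinylogous-ester stabilisation of the fused cyclobutenone may make ring opening so slow that the ynol ether or the vinylketene is consumed first, by ketene dimerisation or by acylation of the product phenol. The fallback uses known chemistry only; it sets out from imide 8 and comes back at 31. Ring A is brought in ready-made and symmetrical, and prenyl is placed by a Claisen rearrangement that has one free ortho position.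

- Ring A electrophile: commercial 2,4,6-trihydroxybenzaldehyde would be silylated at its non-chelated 4-hydroxyl (i-Pr3SiCl, imidazole) to 2,6-dihydroxy-4-(triisopropylsilyloxy)benzaldehyde F1. Protection (MeOCH2Cl, i-Pr2NEt) gives 2,6-bis(methoxymethoxy)-4-(triisopropylsilyloxy)benzaldehyde F2, reduction (NaBH4) gives [2,6-bis(methoxymethoxy)-4-(triisopropylsilyloxy)phenyl]methanol F3, and CBr4 with PPh3 gives 2-(bromomethyl)-1,3-bis(methoxymethoxy)-5-(triisopropylsilyloxy)benzene F4, used at once.
- Coupling and ring C: the sodium enolate of 8 (NaN(SiMe3)2, THF, −78 °C) would be alkylated by F4, with the facial sense of step 5, to (4R)-4-benzyl-3-{(2R)-3-[2,6-bis(methoxymethoxy)-4-(triisopropylsilyloxy)phenyl]-2-[2-methoxy-4-(triisopropylsilyloxy)phenyl]propanoyl}-1,3-oxazolidin-2-one F5. LiBH4 gives (2R)-3-[2,6-bis(methoxymethoxy)-4-(triisopropylsilyloxy)phenyl]-2-[2-methoxy-4-(triisopropylsilyloxy)phenyl]propan-1-ol F6, and HCl in methanol gives 2-{(2R)-3-hydroxy-2-[2-methoxy-4-(triisopropylsilyloxy)phenyl]propyl}-5-(triisopropylsilyloxy)benzene-1,3-diol F7. Mitsunobu closure onto either of the two equivalent phenols gives (3R)-3-[2-methoxy-4-(triisopropylsilyloxy)phenyl]-7-(triisopropylsilyloxy)chroman-5-ol F8.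
- Prenyl and end game: Pd(PPh3)4-catalysed O-alkylation with tert-butyl 2-methylbut-3-en-2-yl carbonate gives (3R)-3-[2-methoxy-4-(triisopropylsilyloxy)phenyl]-5-(2-methylbut-3-en-2-yloxy)-7-(triisopropylsilyloxy)chroman F9. Its aromatic Claisen rearrangement (toluene, 110 °C) can only reach C6 and gives (3R)-3-[2-methoxy-4-(triisopropylsilyloxy)phenyl]-6-(3-methylbut-2-enyl)-7-(triisopropylsilyloxy)chroman-5-ol F10. Methylation (MeI, K2CO3, acetone) gives (3R)-5-methoxy-3-[2-methoxy-4-(triisopropylsilyloxy)phenyl]-6-(3-methylbut-2-enyl)-7-(triisopropylsilyloxy)chroman F11, and Bu4NF removes both silyl groups to give 31.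

**Step 8.** The silyl ether oxygen may attack the acyl chloride intramolecularly (lactonisation with loss of the silyl group), or the aldoketene may dimerise faster than it adds to the ynol ether. The fallback sets out from 12 and comes back at 21. The oxygen is carried as a leaving group, so no nucleophilic oxygen faces the acyl chloride, and ring C is closed by displacement. Alcohol 12 would be converted (PPh3, CCl4) into tert-butyl (4R)-5-chloro-4-[2-methoxy-4-(triisopropylsilyloxy)phenyl]pentanoate F12, and CF3CO2H gives (4R)-5-chloro-4-[2-methoxy-4-(triisopropylsilyloxy)phenyl]pentanoic acid F13. Under the conditions of step 8 this passes through (4R)-5-chloro-4-[2-methoxy-4-(triisopropylsilyloxy)phenyl]pentanoyl chloride F14 and (4R)-5-chloro-4-[2-methoxy-4-(triisopropylsilyloxy)phenyl]pent-1-en-1-one F15 and, with 16, gives 4-{(2R)-3-chloro-2-[2-methoxy-4-(triisopropylsilyloxy)phenyl]propyl}-3-ethoxycyclobut-2-en-1-one F16. Aqueous HCl gives 2-{(2R)-3-chloro-2-[2-methoxy-4-(triisopropylsilyloxy)phenyl]propyl}-3-hydroxycyclobut-2-en-1-one F17, and Cs2CO3 with NaI in DMF closes the ring by O-alkylation to 21.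

**Step 5.** The Lewis acid may oligomerise the acrylate before the stabilised arylacetyl enolate adds, and the diastereomer ratio may erode if the α-aryl imide is re-enolised by the amine. The fallback sets out from 8 and comes back at 15. It replaces the Michael addition by alkylation of the sodium enolate with allyl iodide and a later oxidation-state adjustment. The alkylation would give (4R)-4-benzyl-3-{(2R)-2-[2-methoxy-4-(triisopropylsilyloxy)phenyl]pent-4-enoyl}-1,3-oxazolidin-2-one F18, and LiBH4 gives (2R)-2-[2-methoxy-4-(triisopropylsilyloxy)phenyl]pent-4-en-1-ol F19. Silylation (t-BuMe2SiCl, imidazole) gives tert-butyl{[(2R)-2-[2-methoxy-4-(triisopropylsilyloxy)phenyl]pent-4-enyl]oxy}dimethylsilane F20, and hydroboration (9-BBN, then NaBO3) gives (4R)-5-(tert-butyldimethylsilyloxy)-4-[2-methoxy-4-(triisopropylsilyloxy)phenyl]pentan-1-ol F21. Oxidation (TEMPO, PhI(OAc)2, aqueous MeCN) then gives acid 15.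

**Step 10.** Intermolecular etherification (oligomers) or alkylation of the reduced azodicarboxylate may compete with ring closure, because the strongly acidic enol gives a weakly nucleophilic anion. The fallback sets out from 20 and comes back at 21 and makes the other C–O bond. Acid-catalysed cyclodehydration (TsOH, toluene, 4 Å molecular sieves, 80 °C) lets the primary alcohol add to the protonated vinylogous acid and lose water, as in the esterification of cyclic 1,3-diones. The alcohol oxygen is kept and no new compound is made.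

## Further compounds

F1 | step 12 | 2,6-dihydroxy-4-(triisopropylsilyloxy)benzaldehyde | O=Cc1c(O)cc(O[Si](C(C)C)(C(C)C)C(C)C)cc1O
F2 | step 12 | 2,6-bis(methoxymethoxy)-4-(triisopropylsilyloxy)benzaldehyde | O=Cc1c(OCOC)cc(O[Si](C(C)C)(C(C)C)C(C)C)cc1OCOC
F3 | step 12 | [2,6-bis(methoxymethoxy)-4-(triisopropylsilyloxy)phenyl]methanol | OCc1c(OCOC)cc(O[Si](C(C)C)(C(C)C)C(C)C)cc1OCOC
F4 | step 12 | 2-(bromomethyl)-1,3-bis(methoxymethoxy)-5-(triisopropylsilyloxy)benzene | BrCc1c(OCOC)cc(O[Si](C(C)C)(C(C)C)C(C)C)cc1OCOC
F5 | step 12 | (4R)-4-benzyl-3-{(2R)-3-[2,6-bis(methoxymethoxy)-4-(triisopropylsilyloxy)phenyl]-2-[2-methoxy-4-(triisopropylsilyloxy)phenyl]propanoyl}-1,3-oxazolidin-2-one | COc1cc(O[Si](C(C)C)(C(C)C)C(C)C)ccc1[C@@H](Cc1c(OCOC)cc(O[Si](C(C)C)(C(C)C)C(C)C)cc1OCOC)C(=O)N1[C@H](Cc2ccccc2)COC1=O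
F6 | step 12 | (2R)-3-[2,6-bis(methoxymethoxy)-4-(triisopropylsilyloxy)phenyl]-2-[2-methoxy-4-(triisopropylsilyloxy)phenyl]propan-1-ol | COc1cc(O[Si](C(C)C)(C(C)C)C(C)C)ccc1[C@@H](Cc1c(OCOC)cc(O[Si](C(C)C)(C(C)C)C(C)C)cc1OCOC)CO
F7 | step 12 | 2-{(2R)-3-hydroxy-2-[2-methoxy-4-(triisopropylsilyloxy)phenyl]propyl}-5-(triisopropylsilyloxy)benzene-1,3-diol | COc1cc(O[Si](C(C)C)(C(C)C)C(C)C)ccc1[C@@H](Cc1c(O)cc(O[Si](C(C)C)(C(C)C)C(C)C)cc1O)CO
F8 | step 12 | (3R)-3-[2-methoxy-4-(triisopropylsilyloxy)phenyl]-7-(triisopropylsilyloxy)chroman-5-ol | COc1cc(O[Si](C(C)C)(C(C)C)C(C)C)ccc1[C@@H]1COc2cc(O[Si](C(C)C)(C(C)C)C(C)C)cc(O)c2C1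
F9 | step 12 | (3R)-3-[2-methoxy-4-(triisopropylsilyloxy)phenyl]-5-(2-methylbut-3-en-2-yloxy)-7-(triisopropylsilyloxy)chroman | COc1cc(O[Si](C(C)C)(C(C)C)C(C)C)ccc1[C@@H]1COc2cc(O[Si](C(C)C)(C(C)C)C(C)C)cc(OC(C)(C)C=C)c2C1
F10 | step 12 | (3R)-3-[2-methoxy-4-(triisopropylsilyloxy)phenyl]-6-(3-methylbut-2-enyl)-7-(triisopropylsilyloxy)chroman-5-ol | COc1cc(O[Si](C(C)C)(C(C)C)C(C)C)ccc1[C@@H]1COc2cc(O[Si](C(C)C)(C(C)C)C(C)C)c(CC=C(C)C)c(O)c2C1
F11 | step 12 | (3R)-5-methoxy-3-[2-methoxy-4-(triisopropylsilyloxy)phenyl]-6-(3-methylbut-2-enyl)-7-(triisopropylsilyloxy)chroman | COc1cc(O[Si](C(C)C)(C(C)C)C(C)C)ccc1[C@@H]1COc2cc(O[Si](C(C)C)(C(C)C)C(C)C)c(CC=C(C)C)c(OC)c2C1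
F12 | step 8 | tert-butyl (4R)-5-chloro-4-[2-methoxy-4-(triisopropylsilyloxy)phenyl]pentanoate | COc1cc(O[Si](C(C)C)(C(C)C)C(C)C)ccc1[C@@H](CCC(=O)OC(C)(C)C)CCl
F13 | step 8 | (4R)-5-chloro-4-[2-methoxy-4-(triisopropylsilyloxy)phenyl]pentanoic acid | COc1cc(O[Si](C(C)C)(C(C)C)C(C)C)ccc1[C@@H](CCC(=O)O)CCl
F14 | step 8 | (4R)-5-chloro-4-[2-methoxy-4-(triisopropylsilyloxy)phenyl]pentanoyl chloride | COc1cc(O[Si](C(C)C)(C(C)C)C(C)C)ccc1[C@@H](CCC(=O)Cl)CCl
F15 | step 8 | (4R)-5-chloro-4-[2-methoxy-4-(triisopropylsilyloxy)phenyl]pent-1-en-1-one | COc1cc(O[Si](C(C)C)(C(C)C)C(C)C)ccc1[C@@H](CC=C=O)CCl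
F16 | step 8 | 4-{(2R)-3-chloro-2-[2-methoxy-4-(triisopropylsilyloxy)phenyl]propyl}-3-ethoxycyclobut-2-en-1-one | CCOC1=CC(=O)C1C[C@@H](CCl)c1ccc(O[Si](C(C)C)(C(C)C)C(C)C)cc1OC
F17 | step 8 | 2-{(2R)-3-chloro-2-[2-methoxy-4-(triisopropylsilyloxy)phenyl]propyl}-3-hydroxycyclobut-2-en-1-one | OC1=C(C[C@@H](CCl)c2ccc(O[Si](C(C)C)(C(C)C)C(C)C)cc2OC)C(=O)C1
F18 | step 5 | (4R)-4-benzyl-3-{(2R)-2-[2-methoxy-4-(triisopropylsilyloxy)phenyl]pent-4-enoyl}-1,3-oxazolidin-2-one | COc1cc(O[Si](C(C)C)(C(C)C)C(C)C)ccc1[C@@H](CC=C)C(=O)N1[C@H](Cc2ccccc2)COC1=O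
F19 | step 5 | (2R)-2-[2-methoxy-4-(triisopropylsilyloxy)phenyl]pent-4-en-1-ol | COc1cc(O[Si](C(C)C)(C(C)C)C(C)C)ccc1[C@@H](CC=C)CO
F20 | step 5 | tert-butyl{[(2R)-2-[2-methoxy-4-(triisopropylsilyloxy)phenyl]pent-4-enyl]oxy}dimethylsilane | COc1cc(O[Si](C(C)C)(C(C)C)C(C)C)ccc1[C@@H](CC=C)CO[Si](C)(C)C(C)(C)C
F21 | step 5 | (4R)-5-(tert-butyldimethylsilyloxy)-4-[2-methoxy-4-(triisopropylsilyloxy)phenyl]pentan-1-ol | COc1cc(O[Si](C(C)C)(C(C)C)C(C)C)ccc1[C@@H](CCCO)CO[Si](C)(C)C(C)(C)C
F0 | step 10 | none | none
A1 | alternative 1 | 2-{(1R)-1-[2-methoxy-4-(methoxymethoxy)phenyl]-2-[2-methoxy-4,6-bis(methoxymethoxy)-3-(3-methylbut-2-enyl)phenyl]ethyl}-4,4,5,5-tetramethyl-1,3,2-dioxaborolane | COc1cc(OCOC)ccc1[C@@H](Cc1c(OC)c(CC=C(C)C)c(OCOC)cc1OCOC)B1OC(C)(C)C(C)(C)O1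
A2 | alternative 1 | 2-methoxy-4,6-bis(methoxymethoxy)-3-(3-methylbut-2-enyl)phenyl trifluoromethanesulfonate | COc1c(CC=C(C)C)c(OCOC)cc(OCOC)c1OS(=O)(=O)C(F)(F)F
A3 | alternative 2 | (3R)-5-methoxy-3-[2-methoxy-4-(methoxymethoxy)phenyl]-7-(methoxymethoxy)-6-(3-methylbut-2-enyl)chroman | COc1cc(OCOC)ccc1[C@@H]1COc2cc(OCOC)c(CC=C(C)C)c(OC)c2C1
A4 | alternative 2 | 3-methoxy-2-{2-[2-methoxy-4-(methoxymethoxy)phenyl]prop-2-enyl}-5-(methoxymethoxy)-4-(3-methylbut-2-enyl)phenol | COc1cc(OCOC)ccc1C(=C)Cc1c(O)cc(OCOC)c(CC=C(C)C)c1OC
A5 | alternative 3 | (3R)-5-methoxy-3-[2-methoxy-4-(methoxymethoxy)phenyl]-7-(methoxymethoxy)-6-(3-methylbut-2-enyl)-3,4-dihydrochromen-2-one | COc1cc(OCOC)ccc1[C@@H]1C(=O)Oc2cc(OCOC)c(CC=C(C)C)c(OC)c2C1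
A6 | alternative 3 | 3-methoxy-5-(methoxymethoxy)-4-(3-methylbut-2-enyl)-2-[(4-methylphenyl)sulfonylmethyl]phenol | COc1c(CS(=O)(=O)c2ccc(C)cc2)c(O)cc(OCOC)c1CC=C(C)C
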